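## Retrosynthetic overview

1. Ring numbering: C1 ketone, C2 (bearing C7H2OH)=C3, C4 (O-propanoyl), C5 (isopropyl), C6 (O-acyl). The last bond made is C2–C7, by Morita–Baylis–Hillman hydroxymethylation of the 2-unsubstituted enone.
2. The only ring is formed once, by ring-closing metathesis (C2=C3), from an acyclic α′-acyloxy vinyl ketone that already carries C4, C5 and C6.
3. Key disconnection C1–C6 (two carbonyl-type carbons): C1 enters as an acryloyl anion equivalent, 1-lithio-1-methoxyallene, adding to the C6 aldehyde. The alkoxide is acylated in the same flask by the side-chain acid chloride, so the bond, the C6 stereocentre and the C6 ester arise in one operation.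
4. The C6 aldehyde comes from an auxiliary-controlled anti-aldol (C4–C5) of an isovaleryl imide with acrolein, then propanoylation and reductive release.
5. The side-chain acid chloride comes from Wittig olefination of silyloxyacetaldehyde, saponification and chlorination.

Assumption: the MgBr2·OEt2-catalysed aldol of the (S)-4-benzylthiazolidinethione imide is taken to give the (2S,3S)-anti adduct; if the facial sense proved opposite, the (R)-auxiliary would be used with no other change.

## Route

Step 1
Reactants: 1 (4S)-4-benzyl-1,3-thiazolidine-2-thione; 2 3-methylbutanoyl chloride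
Product: 3 N-(3-methylbutanoyl)-(4S)-4-benzylthiazolidine-2-thione
Conditions: Et3N, DMAP (cat.), CH2Cl2, 0 °C to rt
Reagents that add atoms: none
Why: Nucleophilic acyl substitution (N-acylation) of the acidic thiazolidinethione N–H gives the imide that can be enolised under soft conditions, and no stereocentre is created.

Step 2
Reactants: 3 N-(3-methylbutanoyl)-(4S)-4-benzylthiazolidine-2-thione; 4 prop-2-enal (acrolein)
Product: 6 (2S,3S)-3-hydroxy-2-isopropylpent-4-enoyl imide, via trimethylsilyl ether 5 (not isolated)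
Conditions: MgBr2·OEt2 (0.2 equiv), Et3N, TMSCl, EtOAc, 23 °C; then 1 M HCl, THF
Reagents that add atoms: none
Why: Evans magnesium halide-catalysed direct anti-aldol reaction, in which soft enolisation gives the Z-enolate, the benzyl group of the auxiliary shields one enolate face and a boat-like transition state gives the anti adduct, setting C5 (S) and C4 (S) of the target while TMSCl silylates the aldolate to turn the catalyst over.

Step 3
Reactants: 6 (2S,3S)-3-hydroxy-2-isopropylpent-4-enoyl imide
Product: 7 (2S,3S)-2-isopropyl-3-(propanoyloxy)pent-4-enoyl imide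
Conditions: (EtCO)2O, pyridine, DMAP (cat.), CH2Cl2, 0 °C
Reagents that add atoms: propanoic anhydride, CCC(=O)OC(=O)CC
Why: DMAP-catalysed O-acylation (esterification) installs the C4 propanoate under cold, weakly basic conditions so that E1cB loss of the β-oxygen does not compete, and the stereocentres are untouched.

Step 4
Reactants: 7 (2S,3S)-2-isopropyl-3-(propanoyloxy)pent-4-enoyl imide
Product: 8 (3S,4S)-4-formyl-5-methylhex-1-en-3-yl propanoate
Conditions: iBu2AlH (1.2 equiv), CH2Cl2, −78 °C; aq. potassium sodium tartrate; crude aldehyde used at once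
Reagents that add atoms: none
Why: Reductive cleavage of an N-acylthiazolidinethione with iBu2AlH, in which the very electrophilic thioimide is reduced at −78 °C to an aluminium hemiaminal that releases the aldehyde only on work-up, so the propanoate survives and C5 is not epimerised.

Step 5
Reactants: 9 [(tert-butyldimethylsilyl)oxy]acetaldehyde; 10 ethyl 2-(triphenylphosphoranylidene)propanoate
Product: 11 ethyl (2E)-4-[(tert-butyldimethylsilyl)oxy]-2-methylbut-2-enoate
Conditions: CH2Cl2, rt
Reagents that add atoms: none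
Why: Wittig olefination with a stabilised α-methyl ylide gives the trisubstituted enoate with E geometry (ester trans to the CH2OSi group).

Step 6
Reactants: 11 ethyl (2E)-4-[(tert-butyldimethylsilyl)oxy]-2-methylbut-2-enoate
Product: 12 (2E)-4-[(tert-butyldimethylsilyl)oxy]-2-methylbut-2-enoic acid
Conditions: LiOH·H2O, THF/H2O, rt; then 1 M HCl to pH 4, 0 °C
Reagents that add atoms: lithium hydroxide, [Li+].[OH-]
Why: Saponification (ester hydrolysis) leaves the primary silyl ether and the E double bond intact.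

Step 7
Reactants: 12 (2E)-4-[(tert-butyldimethylsilyl)oxy]-2-methylbut-2-enoic acid
Product: 13 (2E)-4-[(tert-butyldimethylsilyl)oxy]-2-methylbut-2-enoyl chloride
Conditions: 1-chloro-N,N,2-trimethylprop-1-en-1-amine, CH2Cl2, 0 °C to rt; concentrated and used crude
Reagents that add atoms: 1-chloro-N,N,2-trimethylprop-1-en-1-amine (Ghosez reagent), CC(C)=C(Cl)N(C)C
Why: Neutral acid chloride formation with the Ghosez α-chloroenamine generates no HCl, so the silyl ether and the E geometry are kept.

Step 8
Reactants: 14 1-methoxypropa-1,2-diene (methoxyallene); 8 (3S,4S)-4-formyl-5-methylhex-1-en-3-yl propanoate; 13 (2E)-4-[(tert-butyldimethylsilyl)oxy]-2-methylbut-2-enoyl chloride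
Product: 18 (3S,4S,5R)-5-{[(2E)-4-hydroxy-2-methylbut-2-enoyl]oxy}-6-oxo-4-(propan-2-yl)octa-1,7-dien-3-yl propanoate, via lithiated methoxyallene 15 (not isolated), via lithium alkoxide 16 (not isolated), via allenyl ester 17 (not isolated)
Conditions: nBuLi, THF, −40 °C (14 to 15); add 8, −78 °C; add 13, −78 to −40 °C; then 48% aq. HF, MeCN, 0 °C to rt
Reagents that add atoms: water, O
Why: Nucleophilic acylation with an acyl anion equivalent (lithiated alkoxyallene as masked acryloyl anion), in which the C1 carbanion adds to the C6 aldehyde under Felkin–Anh control reinforced by 1,3-anti induction from the β-propanoyloxy group of the anti-configured aldehyde to set C6 as R, the alkoxide is O-acylated at −78 °C before the propanoyl group can migrate, and aqueous HF then hydrolyses the 1-alkoxyallene to the vinyl ketone and removes the silyl ether.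

Step 9
Reactants: 18 (3S,4S,5R)-5-{[(2E)-4-hydroxy-2-methylbut-2-enoyl]oxy}-6-oxo-4-(propan-2-yl)octa-1,7-dien-3-yl propanoate
Product: 19 (1R,5S,6S)-2-oxo-6-(propan-2-yl)-5-(propanoyloxy)cyclohex-3-en-1-yl (2E)-4-hydroxy-2-methylbut-2-enoate
Conditions: second-generation Grubbs catalyst (H2IMes)(PCy3)Cl2Ru=CHPh (5 mol%), CH2Cl2 (0.005 M), 40 °C
Reagents that add atoms: none
Why: Ring-closing metathesis between the vinyl ketone and the allylic vinyl group closes the six-membered enone with loss of ethene, while the trisubstituted side-chain enoate is inert and no stereocentre is touched.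

Step 10
Reactants: 19 (1R,5S,6S)-2-oxo-6-(propan-2-yl)-5-(propanoyloxy)cyclohex-3-en-1-yl (2E)-4-hydroxy-2-methylbut-2-enoate
Product: 20 CNP0285949.1
Conditions: 37% aq. HCHO, DMAP (0.3 equiv), THF, rt
Reagents that add atoms: formaldehyde, C=O
Why: Morita–Baylis–Hillman reaction, in which DMAP adds to C3, the resulting enolate is hydroxymethylated at C2 by formaldehyde and loss of DMAP restores the enone, the weak base leaving C4, C5 and C6 untouched (the trans-diequatorial C5/C6 arrangement present is also the thermodynamic one).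

## Compound list

1 | (4S)-4-benzyl-1,3-thiazolidine-2-thione | S=C1N[C@@H](Cc2ccccc2)CS1 | starting material
2 | 3-methylbutanoyl chloride | CC(C)CC(=O)Cl | starting material
3 | 1-[(4S)-4-benzyl-2-sulfanylidene-1,3-thiazolidin-3-yl]-3-methylbutan-1-one | CC(C)CC(=O)N1[C@@H](Cc2ccccc2)CSC1=S | intermediate
4 | prop-2-enal (acrolein) | C=CC=O | starting material
5 | (2S,3S)-1-[(4S)-4-benzyl-2-sulfanylidene-1,3-thiazolidin-3-yl]-2-(propan-2-yl)-3-[(trimethylsilyl)oxy]pent-4-en-1-one | S=C1SC[C@H](Cc2ccccc2)N1C(=O)[C@@H](C(C)C)[C@@H](O[Si](C)(C)C)C=C | intermediate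
6 | (2S,3S)-1-[(4S)-4-benzyl-2-sulfanylidene-1,3-thiazolidin-3-yl]-3-hydroxy-2-(propan-2-yl)pent-4-en-1-one | S=C1SC[C@H](Cc2ccccc2)N1C(=O)[C@@H](C(C)C)[C@@H](O)C=C | intermediate
7 | (3S,4S)-4-{[(4S)-4-benzyl-2-sulfanylidene-1,3-thiazolidin-3-yl]carbonyl}-5-methylhex-1-en-3-yl propanoate | S=C1SC[C@H](Cc2ccccc2)N1C(=O)[C@@H](C(C)C)[C@@H](OC(=O)CC)C=C | intermediate
8 | (3S,4S)-4-formyl-5-methylhex-1-en-3-yl propanoate | O=C[C@@H](C(C)C)[C@@H](OC(=O)CC)C=C | intermediate
9 | [(tert-butyldimethylsilyl)oxy]acetaldehyde | O=CCO[Si](C)(C)C(C)(C)C | starting material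
10 | ethyl 2-(triphenylphosphoranylidene)propanoate | CCOC(=O)C(C)=P(c1ccccc1)(c1ccccc1)c1ccccc1 | starting material
11 | ethyl (2E)-4-[(tert-butyldimethylsilyl)oxy]-2-methylbut-2-enoate | CCOC(=O)/C(C)=C/CO[Si](C)(C)C(C)(C)C | intermediate
12 | (2E)-4-[(tert-butyldimethylsilyl)oxy]-2-methylbut-2-enoic acid | OC(=O)/C(C)=C/CO[Si](C)(C)C(C)(C)C | intermediate
13 | (2E)-4-[(tert-butyldimethylsilyl)oxy]-2-methylbut-2-enoyl chloride | ClC(=O)/C(C)=C/CO[Si](C)(C)C(C)(C)C | intermediate
14 | 1-methoxypropa-1,2-diene (methoxyallene) | C=C=COC | starting material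
15 | (1-methoxypropa-1,2-dien-1-yl)lithium | C=C=C([Li])OC | intermediate
16 | lithium (3S,4R,5R)-6-methoxy-4-(propan-2-yl)-3-(propanoyloxy)octa-1,6,7-trien-5-olate | C=C=C(OC)[C@H]([O-])[C@@H](C(C)C)[C@@H](OC(=O)CC)C=C.[Li+] | intermediate
17 | (3S,4S,5R)-5-({(2E)-4-[(tert-butyldimethylsilyl)oxy]-2-methylbut-2-enoyl}oxy)-6-methoxy-4-(propan-2-yl)octa-1,6,7-trien-3-yl propanoate | C=C=C(OC)[C@H](OC(=O)/C(C)=C/CO[Si](C)(C)C(C)(C)C)[C@@H](C(C)C)[C@@H](OC(=O)CC)C=C | intermediate
18 | (3S,4S,5R)-5-{[(2E)-4-hydroxy-2-methylbut-2-enoyl]oxy}-6-oxo-4-(propan-2-yl)octa-1,7-dien-3-yl propanoate | C=CC(=O)[C@H](OC(=O)/C(C)=C/CO)[C@@H](C(C)C)[C@@H](OC(=O)CC)C=C | intermediate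
19 | (1R,5S,6S)-2-oxo-6-(propan-2-yl)-5-(propanoyloxy)cyclohex-3-en-1-yl (2E)-4-hydroxy-2-methylbut-2-enoate | CCC(=O)O[C@H]1C=CC(=O)[C@H](OC(=O)/C(C)=C/CO)[C@H]1C(C)C | intermediate
20 | (1R,5S,6S)-3-(hydroxymethyl)-2-oxo-6-(propan-2-yl)-5-(propanoyloxy)cyclohex-3-en-1-yl (2E)-4-hydroxy-2-methylbut-2-enoate (CNP0285949.1) | CCC(=O)O[C@H]1C=C(CO)C(=O)[C@H](OC(=O)/C(C)=C/CO)[C@H]1C(C)C | target

## Step count and risks

Total step count: 10. Longest linear sequence: 7 (steps 1, 2, 3, 4, 8, 9, 10).

Most likely to fail, with one fallback each: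

Step 8 (one-flask addition, acylation and hydrolysis). The alkoxide 16 may shift the C4 propanoyl group or deprotonate 13 to a vinylketene before O-acylation, aldehyde 8 may enolise and lose propanoate, and the Felkin preference at C6 may be modest. The fallback sets out from 8 and returns at 19. The adduct of 15 and 8 is quenched at −78 °C with AcOH and isolated as the allenyl carbinol F1. Hydrolysis with 5% aq. H2SO4 in THF gives the α′-hydroxy vinyl ketone F2. Ring-closing metathesis with the second-generation Grubbs catalyst then gives the cyclic hydroxy enone F3, in which the trans-1,3 arrangement of the C4 ester and the C6 hydroxyl rules out acyl transfer. Steglich esterification with acid 12 (DCC, DMAP) gives the silyl-protected diester F4, and aq. HF in MeCN returns 19.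

Step 10 (hydroxymethylation of a hindered, 4-substituted enone that carries base-sensitive esters). The fallback sets out from 19 and returns at 20. α-Iodination (I2, pyridine, CH2Cl2) gives the 2-iodo enone F5, and Stille coupling with (tributylstannyl)methanol (Pd(PPh3)4, dioxane, 80 °C) installs the CH2OH group.

Step 4 (the propanoate may be over-reduced, and the β-acyloxy aldehyde 8 may eliminate or epimerise while the auxiliary is removed). The fallback sets out from 6 and returns at 8. Aminolysis of the thioimide with MeNHOMe·HCl and imidazole in CH2Cl2 gives the hydroxy Weinreb amide F6, and propanoylation ((EtCO)2O, pyridine) gives the ester amide F7. Reduction with iBu2AlH (THF, −78 °C) through the chelated tetrahedral intermediate then releases 8, with only a volatile, water-soluble amine as by-product, so no chromatography of the labile aldehyde is needed.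

## Further compounds

F1 | step 8 | (3S,4R,5R)-5-hydroxy-6-methoxy-4-(propan-2-yl)octa-1,6,7-trien-3-yl propanoate | C=C=C(OC)[C@H](O)[C@@H](C(C)C)[C@@H](OC(=O)CC)C=C
F2 | step 8 | (3S,4R,5R)-5-hydroxy-6-oxo-4-(propan-2-yl)octa-1,7-dien-3-yl propanoate | C=CC(=O)[C@H](O)[C@@H](C(C)C)[C@@H](OC(=O)CC)C=C
F3 | step 8 | (1S,5R,6R)-5-hydroxy-4-oxo-6-(propan-2-yl)cyclohex-2-en-1-yl propanoate | CCC(=O)O[C@H]1C=CC(=O)[C@H](O)[C@H]1C(C)C
F4 | step 8 | (1R,5S,6S)-2-oxo-6-(propan-2-yl)-5-(propanoyloxy)cyclohex-3-en-1-yl (2E)-4-[(tert-butyldimethylsilyl)oxy]-2-methylbut-2-enoate | CCC(=O)O[C@H]1C=CC(=O)[C@H](OC(=O)/C(C)=C/CO[Si](C)(C)C(C)(C)C)[C@H]1C(C)C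
F5 | step 10 | (1R,5R,6S)-3-iodo-2-oxo-6-(propan-2-yl)-5-(propanoyloxy)cyclohex-3-en-1-yl (2E)-4-hydroxy-2-methylbut-2-enoate | CCC(=O)O[C@H]1C=C(I)C(=O)[C@H](OC(=O)/C(C)=C/CO)[C@H]1C(C)C
F6 | step 4 | (2S,3S)-3-hydroxy-N-methoxy-N-methyl-2-(propan-2-yl)pent-4-enamide | CON(C)C(=O)[C@@H](C(C)C)[C@@H](O)C=C
F7 | step 4 | (3S,4S)-4-[methoxy(methyl)carbamoyl]-5-methylhex-1-en-3-yl propanoate | CON(C)C(=O)[C@@H](C(C)C)[C@@H](OC(=O)CC)C=C
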